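**Assumptions (one line each)**
- (S)-But-3-yn-2-ol (1), 5-bromo-1,2,3-trimethoxybenzene (6) and 4-bromo-1,2-dimethoxybenzene (9) are commercial.
- Simple reagents (MeI, EtCOCl, n-BuLi, LDA, etc.) are not numbered.

## Retrosynthetic overview
1. The target (11) is made by reductive etherification of the γ-hydroxy ketone 10. This is the only ring-forming step and it comes last.
2. Compound 10 comes from 3,4-dimethoxyphenylmagnesium bromide adding to aldehyde 8. Aldehyde 8 comes from ozonolysis of the alkene in aryl ketone 7. Ketone 7 comes from the acid 5 plus 3,4,5-trimethoxyphenyllithium.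
3. Acid 5 carries both methyl stereocentres. It is made by an Ireland–Claisen [3,3] rearrangement (the key C3–C4 bond-forming step) of propionate 4.
4. Propionate 4 is made from (S)-(E)-pent-3-en-2-ol (3), whose carbinol centre is transferred into both methyl-bearing carbons. Alcohol 3 is made from the chiral-pool alkynol 1 by methylation and trans-reduction.

## Route

**Step 1**
Reactants: 1, (S)-but-3-yn-2-ol
Product: 2, (S)-pent-3-yn-2-ol
Conditions: n-BuLi (2.1 equiv), THF, −78 → 0 °C; then MeI, HMPA, 0 °C → rt
Reagents that add atoms: iodomethane, CI (its CH3 ends up in 2)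
Why: Alkylation of the alkoxide/acetylide dianion occurs at the more nucleophilic acetylide carbon. The carbinol stereocentre is untouched, so its configuration is retained.

**Step 2**
Reactants: 2
Product: 3, (S,E)-pent-3-en-2-ol, C[C@H](O)/C=C/C
Conditions: Red-Al, Et2O, 0 °C → rt; then aqueous Rochelle salt work-up
Reagents that add atoms: none (hydride only)
Why: Alkoxide-directed trans-hydroalumination of a propargylic alcohol gives the E-allylic alcohol. The carbinol is not affected and is still (S).

**Step 3**
Reactants: 3
Product: 4, (S,E)-pent-3-en-2-yl propanoate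
Conditions: EtCOCl, Et3N, DMAP (cat.), CH2Cl2, 0 °C → rt
Reagents that add atoms: propionyl chloride, CCC(=O)Cl
Why: Simple acylation (esterification) of the secondary alcohol, with no change at the stereocentre.

**Step 4**
Reactants: 4
Product: 5, (2S,3R,4E)-2,3-dimethylhex-4-enoic acid
Conditions: LDA, THF/HMPA (≈4:1), −78 °C; then TBSCl, −78 °C → rt, 12 h; then 1 M HCl, THF, rt
Reagents that add atoms: none (the silyl group is removed on work-up)
Why: In THF/HMPA the ester forms the (Z)-silyl ketene acetal (Me trans to the allyloxy oxygen). Ireland–Claisen [3,3] rearrangement through a chair transition state, with the E-alkene and the carbinol methyl equatorial, forms the C–C bond. It gives the syn-2,3-dimethyl acid and a new E-alkene. The (S)-carbinol fixes the absolute sense as (2S,3R), so both methyl centres are set by 1,3-chirality transfer.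

**Step 5**
Reactants: 5 and 6, 5-bromo-1,2,3-trimethoxybenzene
Product: 7, (2S,3R,4E)-2,3-dimethyl-1-(3,4,5-trimethoxyphenyl)hex-4-en-1-one
Conditions: 6 (2.5 equiv) + n-BuLi (2.5 equiv), THF, −78 °C, 30 min (Br/Li exchange to the aryllithium); add 5, −78 → 0 °C, 2 h; quench with sat. aq. NH4Cl
Reagents that add atoms: 3,4,5-trimethoxyphenyllithium, [Li]c1cc(OC)c(OC)c(OC)c1 (from 6 + n-BuLi)
Why: Organolithium addition to a carboxylic acid gives a stable dilithio tetrahedral intermediate that collapses to the aryl ketone only on work-up. There is no over-addition and no enolate, so the α-stereocentre is not epimerised.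

**Step 6**
Reactants: 7
Product: 8, (2S,3S)-2,3-dimethyl-4-oxo-4-(3,4,5-trimethoxyphenyl)butanal
Conditions: O3, CH2Cl2, −78 °C (stop at the first blue colour); then Me2S, −78 °C → rt; use the crude product immediately
Reagents that add atoms: ozone, [O-][O+]=O (one oxygen becomes the aldehyde C=O)
Why: Ozonolysis (Criegee cleavage with reductive work-up) converts the disubstituted alkene to the aldehyde under neutral conditions. The deactivated aryl ketone ring survives, and the two methyl stereocentres are not touched.

**Step 7**
Reactants: 8 and 9, 4-bromo-1,2-dimethoxybenzene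
Product: 10, (2S,3S)-4-(3,4-dimethoxyphenyl)-4-hydroxy-2,3-dimethyl-1-(3,4,5-trimethoxyphenyl)butan-1-one, obtained as C4 epimers
Conditions: 9 + Mg, THF (ArMgBr), then add 1.2 equiv to 8 in THF at −78 °C; quench with sat. aq. NH4Cl
Reagents that add atoms: 3,4-dimethoxyphenylmagnesium bromide, COc1ccc([Mg]Br)cc1OC (from 9 + Mg)
Why: Grignard addition to the aldehyde is much faster than addition to the electron-rich aryl ketone, so it is chemoselective at −78 °C. The new carbinol forms as a diastereomer mixture, which is tolerated because the next step converges it.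

**Step 8**
Reactants: 10
Product: 11, target (2S,3S,4S,5S)-2-(3,4-dimethoxyphenyl)-3,4-dimethyl-5-(3,4,5-trimethoxyphenyl)tetrahydrofuran
Conditions: Et3SiH (4 equiv), TFA (10 equiv), CH2Cl2, 0 °C → rt
Reagents that add atoms: none (hydride from Et3SiH and a proton only)
Why: Reductive etherification. The hydroxy ketone closes to a hemiketal and then a cyclic oxocarbenium ion, which Et3SiH reduces. This should give the 2,3-trans relationship next to the trans-dimethyl core. The veratryl C–O bond can ionise reversibly in TFA, so the carbinol epimers converge on the thermodynamically favoured all-trans THF. The methyl stereocentres are carried through unchanged.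

## Compound list
1 | (S)-but-3-yn-2-ol | C[C@H](O)C#C | starting material
2 | (S)-pent-3-yn-2-ol | C[C@H](O)C#CC | intermediate
3 | (S,E)-pent-3-en-2-ol | C[C@H](O)/C=C/C | intermediate
4 | (S,E)-pent-3-en-2-yl propanoate | CCC(=O)O[C@@H](C)/C=C/C | intermediate
5 | (2S,3R,4E)-2,3-dimethylhex-4-enoic acid | OC(=O)[C@@H](C)[C@H](C)/C=C/C | intermediate
6 | 5-bromo-1,2,3-trimethoxybenzene | COc1cc(Br)cc(OC)c1OC | starting material
7 | (2S,3R,4E)-2,3-dimethyl-1-(3,4,5-trimethoxyphenyl)hex-4-en-1-one | COc1cc(cc(OC)c1OC)C(=O)[C@@H](C)[C@H](C)/C=C/C | intermediate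
8 | (2S,3S)-2,3-dimethyl-4-oxo-4-(3,4,5-trimethoxyphenyl)butanal | COc1cc(cc(OC)c1OC)C(=O)[C@@H](C)[C@H](C)C=O | intermediate
9 | 4-bromo-1,2-dimethoxybenzene | COc1ccc(Br)cc1OC | starting material
10 | (2S,3S)-4-(3,4-dimethoxyphenyl)-4-hydroxy-2,3-dimethyl-1-(3,4,5-trimethoxyphenyl)butan-1-one (C4 epimers) | COc1cc(cc(OC)c1OC)C(=O)[C@@H](C)[C@H](C)C(O)c1ccc(OC)c(OC)c1 | intermediate
11 | 5-methoxygalbelgin, (2S,3S,4S,5S)-2-(3,4-dimethoxyphenyl)-3,4-dimethyl-5-(3,4,5-trimethoxyphenyl)tetrahydrofuran | COc1ccc([C@H]2O[C@H](c3cc(OC)c(OC)c(OC)c3)[C@@H](C)[C@@H]2C)cc1OC | target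

## Step count
Total steps: 8. Longest linear sequence: 8 steps (1 → 2 → 3 → 4 → 5 → 7 → 8 → 10 → 11 through compounds; the aryl bromides 6 and 9 are commercial and enter at steps 5 and 7).

## Three steps most likely to fail
1. **Step 4, Ireland–Claisen syn selectivity.** The syn:anti ratio depends on clean (Z)-ketene acetal formation.
   - Fallback: switch to a Johnson–Claisen of 3 with CH3C(OEt)3 and cat. EtCO2H at 140 °C, then separate the syn and anti ethyl esters by chromatography. Alternatively, build the 2,3-syn fragment by substrate-controlled enolate alkylation from (S)-Roche ester.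
2. **Step 8, reductive cyclisation.** Risks are over-reduction of the veratryl carbinol to CH2, ketone epimerisation in TFA, and an incomplete C2/C5 diastereomer funnel.
   - Fallback: reduce 10 with NaBH4 to the 1,4-diol mixture, then cyclodehydrate with TsOH or Amberlyst-15 in toluene under thermodynamic control to reach the all-trans THF.
3. **Step 7, Grignard addition to aldehyde 8.** The α-centre of the aldehyde can epimerise, and the Felkin preference likely gives the wrong C4 carbinol epimer as the major product.
   - Fallback: ozonolyse acid 5 directly to the 5-hydroxy-3,4-dimethylbutanolide. Add the aryl Grignard to give the 5-aryl lactone, then add ArLi to make the lactol and reduce with Et3SiH/BF3·OEt2 (the classical lactone route to 2,5-diaryl THF lignans).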